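**Retrosynthetic overview**
- The allylic acetate is installed last, from the C18 silyl ether of the bridged lactone.
- Key disconnection: cut C9–C10 and the lactone O–C1 bond together, giving an acyclic ω-formyl 2-(methoxycarbonyl)allyl carbonate. A palladium/InI umpolung allylation closes the nine-membered carbocycle, and the alkoxide so formed closes the γ-lactone in the same flask.
- The acyclic chain is assembled in one three-component operation: Cu-catalysed carbomagnesiation of an ynoate (C1–C3, C18) by a homoallylic Grignard reagent (C4–C9), aldol capture by (S)-2,6-dimethylhept-5-enal (C10–C17), carbonate quench.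
- Fragments: the E-trisubstituted olefin comes from but-3-yn-1-ol (Zr-catalysed carboalumination, oxirane opening); the ynoate from silylated propargyl alcohol; the aldehyde (C11 stereocentre) from (S)-citronellal by one-carbon degradation.
- Ring order: nine-membered ring first, lactone second, both in one operation; no ring exists before that step.

Locants used in the text: C1 lactone carbonyl; C2=C3 tetrasubstituted alkene (C18 = CH2O on C3); C4, C5 ring CH2; C6=C7 E-alkene (methyl on C7); C8 ring CH2; C9 O-bearing ring CH; C10 ring CH carrying the side chain; C11 side-chain CH(CH3).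
Assumption: (S)-citronellal of high ee and tert-butyldimethyl(prop-2-yn-1-yloxy)silane are bought.

**Route**

Step 1
Reactants: 1 but-3-yn-1-ol
Product: 2 (but-3-yn-1-yloxy)triethylsilane
Conditions: Et3SiCl, imidazole, CH2Cl2, 0 °C to rt
Reagents that add atoms: chlorotriethylsilane CC[Si](Cl)(CC)CC
Why: Standard silyl ether formation on a primary alcohol; the triethylsilyl group is chosen because it can later be removed beside the allylic tert-butyldimethylsilyl ether.

Step 2
Reactants: 2 (but-3-yn-1-yloxy)triethylsilane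
Product: 5 (E)-4-methyl-6-(triethylsilyloxy)hex-3-en-1-ol, via alkenylalane 3 (not isolated), via lithium alkenylaluminate 4 (not isolated)
Conditions: Me3Al (2.5 equiv), Cp2ZrCl2 (0.25 equiv), CH2Cl2, 0 °C to rt; evaporate excess Me3Al; n-BuLi, hexane–THF, −78 to 0 °C; oxirane, 0 °C to rt; aqueous potassium sodium tartrate
Reagents that add atoms: trimethylaluminium C[Al](C)C; oxirane C1CO1
Why: Negishi zirconium-catalysed carboalumination adds methyl and aluminium syn across the terminal alkyne (methyl to the internal carbon), and the derived alkenylaluminate opens oxirane with retention, which fixes the E-trisubstituted C6=C7 olefin.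

Step 3
Reactants: 5 (E)-4-methyl-6-(triethylsilyloxy)hex-3-en-1-ol
Product: 6 (E)-(6-bromo-3-methylhex-3-en-1-yloxy)triethylsilane
Conditions: CBr4, PPh3, 2,6-lutidine, CH2Cl2, 0 °C
Reagents that add atoms: tetrabromomethane BrC(Br)(Br)Br
Why: Appel bromination of the primary alcohol under buffered conditions that leave the silyl ether and the olefin untouched.

Step 4
Reactants: 7 tert-butyldimethyl(prop-2-yn-1-yloxy)silane
Product: 9 methyl 4-(tert-butyldimethylsilyloxy)but-2-ynoate, via lithium acetylide 8 (not isolated)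
Conditions: n-BuLi, THF, −78 °C; ClCO2Me, −78 to 0 °C
Reagents that add atoms: methyl chloroformate COC(=O)Cl
Why: Deprotonation of the terminal alkyne and C-acylation of the acetylide with a chloroformate (alkynoate synthesis).

Step 5
Reactants: 10 (S)-citronellal
Product: 12 (2S)-2,6-dimethylhept-5-enal, via piperidine enamine 11 (not isolated)
Conditions: piperidine, K2CO3, Et2O, 0 °C to rt; filter, concentrate; CuCl (10 mol %), O2 (1 atm), MeCN, rt
Reagents that add atoms: dioxygen O=O
Why: Enamine formation followed by copper-catalysed aerobic cleavage of the enamine C=C bond removes one carbon without touching the trisubstituted olefin; the resident stereocentre (the future C11) takes no part, and the product is kept cold and amine-free to avoid α-epimerisation.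

Step 6
Reactants: 6 (E)-(6-bromo-3-methylhex-3-en-1-yloxy)triethylsilane; 9 methyl 4-(tert-butyldimethylsilyloxy)but-2-ynoate; 12 (2S)-2,6-dimethylhept-5-enal
Product: 16 methyl (2Z,6E)-3-{[(tert-butyldimethylsilyl)oxy]methyl}-2-[(2S)-1-[(methoxycarbonyl)oxy]-2,6-dimethylhept-5-en-1-yl]-7-methyl-9-[(triethylsilyl)oxy]nona-2,6-dienoate (both C1′ epimers), via Grignard reagent 13 (not isolated), via alkenylmagnesium adduct 14 (not isolated), via magnesium aldolate 15 (not isolated)
Conditions: 6, Mg, THF, rt; add to 9, CuI (10 mol %), THF, −78 °C; 12, −78 °C; ClCO2Me, −78 to 0 °C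
Reagents that add atoms: methyl chloroformate COC(=O)Cl
Why: Copper-catalysed syn-carbomagnesiation of the ynoate gives an alkenylmagnesium/allenolate that is trapped by the aldehyde (tandem conjugate addition–aldol) and O-acylated in situ; the new carbinol centre (C10) forms as an epimer mixture that is irrelevant because it becomes an allyl terminus in step 9, and C11 is untouched.

Step 7
Reactants: 16 methyl (2Z,6E)-3-{[(tert-butyldimethylsilyl)oxy]methyl}-2-[(2S)-1-[(methoxycarbonyl)oxy]-2,6-dimethylhept-5-en-1-yl]-7-methyl-9-[(triethylsilyl)oxy]nona-2,6-dienoate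
Product: 17 methyl (2Z,6E)-3-{[(tert-butyldimethylsilyl)oxy]methyl}-9-hydroxy-2-[(2S)-1-[(methoxycarbonyl)oxy]-2,6-dimethylhept-5-en-1-yl]-7-methylnona-2,6-dienoate
Conditions: PPTS (0.2 equiv), MeOH–CH2Cl2, 0 °C
Reagents that add atoms: none
Why: Acid-catalysed methanolysis cleaves the primary triethylsilyl ether much faster than the tert-butyldimethylsilyl ether (selective desilylation); carbonate and ester are inert.

Step 8
Reactants: 17 methyl (2Z,6E)-3-{[(tert-butyldimethylsilyl)oxy]methyl}-9-hydroxy-2-[(2S)-1-[(methoxycarbonyl)oxy]-2,6-dimethylhept-5-en-1-yl]-7-methylnona-2,6-dienoate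
Product: 18 methyl (2Z,6E)-3-{[(tert-butyldimethylsilyl)oxy]methyl}-2-[(2S)-1-[(methoxycarbonyl)oxy]-2,6-dimethylhept-5-en-1-yl]-7-methyl-9-oxonona-2,6-dienoate
Conditions: Dess–Martin periodinane, NaHCO3, CH2Cl2, 0 °C; used at once
Reagents that add atoms: none
Why: Buffered Dess–Martin oxidation gives the β,γ-unsaturated aldehyde under neutral conditions that do not move the C6=C7 double bond into conjugation.

Step 9
Reactants: 18 methyl (2Z,6E)-3-{[(tert-butyldimethylsilyl)oxy]methyl}-2-[(2S)-1-[(methoxycarbonyl)oxy]-2,6-dimethylhept-5-en-1-yl]-7-methyl-9-oxonona-2,6-dienoate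
Product: 21 (1Z,5E,8R,11S)-2-{[(tert-butyldimethylsilyl)oxy]methyl}-6-methyl-11-[(2S)-6-methylhept-5-en-2-yl]-9-oxabicyclo[6.2.1]undeca-1,5-dien-10-one, via allylindium species 19 (not isolated), via indium alkoxide 20 (not isolated)
Conditions: Pd(PPh3)4 (10 mol %), InI (1.5 equiv), THF–DMPU 4:1, rt, slow addition of 18 (final 0.002 M); then PPTS (20 mol %), rt; chromatography
Reagents that add atoms: none
Why: Proposed new method: zerovalent palladium ionises the allylic carbonate (loss of CO2 and methoxide) and InI reduces the resulting π-allylpalladium to a nucleophilic allylindium (trivalent indium) whose two σ-forms interconvert by 1,3-shift; attack on the tethered aldehyde through C3 would give an impossible (E)-cycloheptene, so the C–C bond can only form at C10 (nine-membered ring) and the indium alkoxide then lactonises onto the neighbouring methyl ester, the ring forcing the Z tetrasubstituted C2=C3 olefin and the compact bicyclic transition state placing the side chain of C10 anti to C8 (trans C9/C10), while the sense relative to C11 rests only on allylic 1,2-induction, which is weak and may even favour the other face, so the (8S,11R) trans isomer is removed by chromatography; the closest known reactions are the palladium/InI umpolung carbonyl allylation of allylic carbonates and the intramolecular Barbier allylation–lactonisation of 2-(alkoxycarbonyl)allyl halides used for ten-membered germacranolides.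

Step 10
Reactants: 21 (1Z,5E,8R,11S)-2-{[(tert-butyldimethylsilyl)oxy]methyl}-6-methyl-11-[(2S)-6-methylhept-5-en-2-yl]-9-oxabicyclo[6.2.1]undeca-1,5-dien-10-one
Product: 23 [(1Z,5E,8R,11S)-6-methyl-11-[(2S)-6-methylhept-5-en-2-yl]-10-oxo-9-oxabicyclo[6.2.1]undeca-1,5-dien-2-yl]methyl acetate, via primary alcohol 22 (not isolated)
Conditions: HF·pyridine, pyridine, THF, 0 °C; NaHCO3 wash; crude 22, Ac2O, pyridine, DMAP (cat.), CH2Cl2, 0 °C
Reagents that add atoms: acetic anhydride CC(=O)OC(C)=O
Why: Buffered, non-basic fluoride cleavage of the silyl ether and immediate acetylation cap the primary alcohol before it can attack the cis lactone carbonyl; no stereocentre is touched.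

**Compound list**
1 | but-3-yn-1-ol | C#CCCO | starting material
2 | (but-3-yn-1-yloxy)triethylsilane | C#CCCO[Si](CC)(CC)CC | intermediate
3 | (E)-dimethyl[2-methyl-4-(triethylsilyloxy)but-1-en-1-yl]alane | C[Al](C)/C=C(\C)CCO[Si](CC)(CC)CC | intermediate (not isolated)
4 | lithium (E)-butyldimethyl[2-methyl-4-(triethylsilyloxy)but-1-en-1-yl]aluminate | [Li+].CCCC[Al-](C)(C)/C=C(\C)CCO[Si](CC)(CC)CC | intermediate (not isolated)
5 | (E)-4-methyl-6-(triethylsilyloxy)hex-3-en-1-ol | OCC/C=C(\C)CCO[Si](CC)(CC)CC | intermediate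
6 | (E)-(6-bromo-3-methylhex-3-en-1-yloxy)triethylsilane | BrCC/C=C(\C)CCO[Si](CC)(CC)CC | intermediate
7 | tert-butyldimethyl(prop-2-yn-1-yloxy)silane | C#CCO[Si](C)(C)C(C)(C)C | starting material
8 | [3-(tert-butyldimethylsilyloxy)prop-1-yn-1-yl]lithium | [Li]C#CCO[Si](C)(C)C(C)(C)C | intermediate (not isolated)
9 | methyl 4-(tert-butyldimethylsilyloxy)but-2-ynoate | COC(=O)C#CCO[Si](C)(C)C(C)(C)C | intermediate
10 | (S)-citronellal, (3S)-3,7-dimethyloct-6-enal | O=CC[C@@H](C)CCC=C(C)C | starting material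
11 | 1-[(1E,3S)-3,7-dimethylocta-1,6-dien-1-yl]piperidine | C1CCN(CC1)/C=C/[C@@H](C)CCC=C(C)C | intermediate (not isolated)
12 | (2S)-2,6-dimethylhept-5-enal | O=C[C@@H](C)CCC=C(C)C | intermediate
13 | [(E)-4-methyl-6-(triethylsilyloxy)hex-3-en-1-yl]magnesium bromide | Br[Mg]CC/C=C(\C)CCO[Si](CC)(CC)CC | intermediate (not isolated)
14 | methyl (2E,6E)-2-(bromomagnesio)-3-{[(tert-butyldimethylsilyl)oxy]methyl}-7-methyl-9-[(triethylsilyl)oxy]nona-2,6-dienoate (C4 chain cis to Mg; in equilibrium with the magnesium allenolate) | COC(=O)/C([Mg]Br)=C(\CO[Si](C)(C)C(C)(C)C)CC/C=C(\C)CCO[Si](CC)(CC)CC | intermediate (not isolated)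
15 | bromomagnesium alkoxide of methyl (2Z,6E)-3-{[(tert-butyldimethylsilyl)oxy]methyl}-2-[(2S)-1-hydroxy-2,6-dimethylhept-5-en-1-yl]-7-methyl-9-[(triethylsilyl)oxy]nona-2,6-dienoate (both C1′ epimers) | COC(=O)/C(C(O[Mg]Br)[C@@H](C)CCC=C(C)C)=C(\CO[Si](C)(C)C(C)(C)C)CC/C=C(\C)CCO[Si](CC)(CC)CC | intermediate (not isolated)
16 | methyl (2Z,6E)-3-{[(tert-butyldimethylsilyl)oxy]methyl}-2-[(2S)-1-[(methoxycarbonyl)oxy]-2,6-dimethylhept-5-en-1-yl]-7-methyl-9-[(triethylsilyl)oxy]nona-2,6-dienoate (both C1′ epimers) | COC(=O)/C(C(OC(=O)OC)[C@@H](C)CCC=C(C)C)=C(\CO[Si](C)(C)C(C)(C)C)CC/C=C(\C)CCO[Si](CC)(CC)CC | intermediate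
17 | methyl (2Z,6E)-3-{[(tert-butyldimethylsilyl)oxy]methyl}-9-hydroxy-2-[(2S)-1-[(methoxycarbonyl)oxy]-2,6-dimethylhept-5-en-1-yl]-7-methylnona-2,6-dienoate (both C1′ epimers) | COC(=O)/C(C(OC(=O)OC)[C@@H](C)CCC=C(C)C)=C(\CO[Si](C)(C)C(C)(C)C)CC/C=C(\C)CCO | intermediate
18 | methyl (2Z,6E)-3-{[(tert-butyldimethylsilyl)oxy]methyl}-2-[(2S)-1-[(methoxycarbonyl)oxy]-2,6-dimethylhept-5-en-1-yl]-7-methyl-9-oxonona-2,6-dienoate (both C1′ epimers) | COC(=O)/C(C(OC(=O)OC)[C@@H](C)CCC=C(C)C)=C(\CO[Si](C)(C)C(C)(C)C)CC/C=C(\C)CC=O | intermediate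
19 | methyl (6E)-3-{[(tert-butyldimethylsilyl)oxy]methyl}-2-[(2S)-2,6-dimethylhept-5-en-1-ylidene]-3-[iodo(methoxy)indio]-7-methyl-9-oxonon-6-enoate (C3-bound σ-allyl form shown; equilibrates with the C10-bound form) | CO[In](I)C(CO[Si](C)(C)C(C)(C)C)(CC/C=C(\C)CC=O)C(C(=O)OC)=C[C@@H](C)CCC=C(C)C | intermediate (not isolated)
20 | iodo(methoxy)indium alkoxide of methyl (1Z,5E,8R,9S)-2-{[(tert-butyldimethylsilyl)oxy]methyl}-8-hydroxy-6-methyl-9-[(2S)-6-methylhept-5-en-2-yl]cyclonona-1,5-diene-1-carboxylate | CC(C)(C)[Si](C)(C)OC/C1=C(\C(=O)OC)[C@H]([C@@H](C)CCC=C(C)C)[C@H](O[In](I)OC)C/C(C)=C/CC1 | intermediate (not isolated)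
21 | (1Z,5E,8R,11S)-2-{[(tert-butyldimethylsilyl)oxy]methyl}-6-methyl-11-[(2S)-6-methylhept-5-en-2-yl]-9-oxabicyclo[6.2.1]undeca-1,5-dien-10-one | CC(C)(C)[Si](C)(C)OC/C1=C2\C(=O)O[C@H](C/C(C)=C/CC1)[C@H]2[C@@H](C)CCC=C(C)C | intermediate
22 | (1Z,5E,8R,11S)-2-(hydroxymethyl)-6-methyl-11-[(2S)-6-methylhept-5-en-2-yl]-9-oxabicyclo[6.2.1]undeca-1,5-dien-10-one | OC/C1=C2\C(=O)O[C@H](C/C(C)=C/CC1)[C@H]2[C@@H](C)CCC=C(C)C | intermediate (not isolated)
23 | [(1Z,5E,8R,11S)-6-methyl-11-[(2S)-6-methylhept-5-en-2-yl]-10-oxo-9-oxabicyclo[6.2.1]undeca-1,5-dien-2-yl]methyl acetate | CC(=O)OC/C1=C2\C(=O)O[C@H](C/C(C)=C/CC1)[C@H]2[C@@H](C)CCC=C(C)C | target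

**Totals**
Total step count: 10.
Longest linear sequence: 8 steps (1, 2, 3, 6, 7, 8, 9, 10 from but-3-yn-1-ol); steps 4 and 5 are one-step side branches.

**Steps most likely to fail, with fallbacks**

1. Step 9. The (E)-cyclononene is strained, the C–C bond must form at the allyl terminus C10 (indium on the tertiary C3), oligomerisation and protonation compete, and the C9/C10 sense relative to C11 is only weakly controlled. The fallback drops the palladium/InI umpolung and makes the allyl nucleophile by insertion of divalent chromium into an allylic bromide (Nozaki–Hiyama–Kishi-type Barbier cyclisation); a chiral oxazoline–sulfonamide ligand on chromium can then also select the aldehyde face. It sets out from 6, 9 and 12. The coupling of step 6 is quenched with aqueous NH4Cl instead of ClCO2Me to give the free allylic alcohol methyl (2Z,6E)-3-{[(tert-butyldimethylsilyl)oxy]methyl}-2-[(2S)-1-hydroxy-2,6-dimethylhept-5-en-1-yl]-7-methyl-9-[(triethylsilyl)oxy]nona-2,6-dienoate F1. CBr4/PPh3 (CH2Cl2, 0 °C) converts it into the allylic bromide methyl (2E,6E)-2-[(2S)-1-bromo-2,6-dimethylhept-5-en-1-yl]-3-{[(tert-butyldimethylsilyl)oxy]methyl}-7-methyl-9-[(triethylsilyl)oxy]nona-2,6-dienoate F2 (its allylic isomer would serve equally). PPTS/MeOH removes the triethylsilyl group to give methyl (2E,6E)-2-[(2S)-1-bromo-2,6-dimethylhept-5-en-1-yl]-3-{[(tert-butyldimethylsilyl)oxy]methyl}-9-hydroxy-7-methylnona-2,6-dienoate F3. Buffered Dess–Martin oxidation gives methyl (2E,6E)-2-[(2S)-1-bromo-2,6-dimethylhept-5-en-1-yl]-3-{[(tert-butyldimethylsilyl)oxy]methyl}-7-methyl-9-oxonona-2,6-dienoate F4. Slow addition of F4 to CrCl2 (5 equiv, THF–DMF, rt), then PPTS, closes both rings and comes back to the route at 21.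

2. Step 6. The alkenylmagnesium/allenolate may add sluggishly to the α-branched aldehyde, or protonate and lose olefin geometry. The fallback separates the two C–C bond formations and sets out from 6 and 9. Grignard reagent 13 is added to 9 with CuI as before, but the alkenylmagnesium 14 is quenched with I2 to give the isolable methyl (2E,6E)-3-{[(tert-butyldimethylsilyl)oxy]methyl}-2-iodo-7-methyl-9-[(triethylsilyl)oxy]nona-2,6-dienoate F5. Iodine–magnesium exchange (i-PrMgCl·LiCl, THF, −40 °C) regenerates a configurationally defined alkenylmagnesium free of copper. This adds to 12, and the ClCO2Me quench comes back to the route at 16.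

3. Step 10. The free primary alcohol 22 lies cis to the lactone carbonyl and can translactonise to the fused butenolide before it is acetylated. The fallback avoids any free hydroxyl and sets out from 21. Ph3PBr2 (CH2Cl2, 0 °C) converts the silyl ether directly into (1Z,5E,8R,11S)-2-(bromomethyl)-6-methyl-11-[(2S)-6-methylhept-5-en-2-yl]-9-oxabicyclo[6.2.1]undeca-1,5-dien-10-one F6. SN2 displacement with CsOAc and 18-crown-6 (toluene–DMF, rt) then comes back to the route at 23.

**Further compounds**
F1 | step 9 | methyl (2Z,6E)-3-{[(tert-butyldimethylsilyl)oxy]methyl}-2-[(2S)-1-hydroxy-2,6-dimethylhept-5-en-1-yl]-7-methyl-9-[(triethylsilyl)oxy]nona-2,6-dienoate | COC(=O)/C(C(O)[C@@H](C)CCC=C(C)C)=C(\CO[Si](C)(C)C(C)(C)C)CC/C=C(\C)CCO[Si](CC)(CC)CC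
F2 | step 9 | methyl (2E,6E)-2-[(2S)-1-bromo-2,6-dimethylhept-5-en-1-yl]-3-{[(tert-butyldimethylsilyl)oxy]methyl}-7-methyl-9-[(triethylsilyl)oxy]nona-2,6-dienoate | COC(=O)/C(C(Br)[C@@H](C)CCC=C(C)C)=C(\CO[Si](C)(C)C(C)(C)C)CC/C=C(\C)CCO[Si](CC)(CC)CC
F3 | step 9 | methyl (2E,6E)-2-[(2S)-1-bromo-2,6-dimethylhept-5-en-1-yl]-3-{[(tert-butyldimethylsilyl)oxy]methyl}-9-hydroxy-7-methylnona-2,6-dienoate | COC(=O)/C(C(Br)[C@@H](C)CCC=C(C)C)=C(\CO[Si](C)(C)C(C)(C)C)CC/C=C(\C)CCO
F4 | step 9 | methyl (2E,6E)-2-[(2S)-1-bromo-2,6-dimethylhept-5-en-1-yl]-3-{[(tert-butyldimethylsilyl)oxy]methyl}-7-methyl-9-oxonona-2,6-dienoate | COC(=O)/C(C(Br)[C@@H](C)CCC=C(C)C)=C(\CO[Si](C)(C)C(C)(C)C)CC/C=C(\C)CC=O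
F5 | step 6 | methyl (2E,6E)-3-{[(tert-butyldimethylsilyl)oxy]methyl}-2-iodo-7-methyl-9-[(triethylsilyl)oxy]nona-2,6-dienoate | COC(=O)/C(I)=C(\CO[Si](C)(C)C(C)(C)C)CC/C=C(\C)CCO[Si](CC)(CC)CC
F6 | step 10 | (1Z,5E,8R,11S)-2-(bromomethyl)-6-methyl-11-[(2S)-6-methylhept-5-en-2-yl]-9-oxabicyclo[6.2.1]undeca-1,5-dien-10-one | BrC/C1=C2\C(=O)O[C@H](C/C(C)=C/CC1)[C@H]2[C@@H](C)CCC=C(C)C
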